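**Plan**

- Numbering used throughout: C1 exocyclic CH2; C2–C6 with the fusion carbons C7 and C11 form the seven-membered ring (C6 = CMe2); C8–C10 complete the five-membered ring (C10 quaternary); C12 side-chain CH; C13 lactone CH.
- Retrosynthetic cuts, in order: the lactone CH2–C13 bond (carbene C–H insertion) and the two ester C–O bonds; C12–C13 (auxiliary alkylation); after placing OH on C4, the C3–C4 bond (carbonyl-ene, opens the seven-membered ring); then C2=CH2, C6–C7, C2–C11 and the C10–allyl bond.
- Feature that allows the ene cut: the exocyclic C1=C2 alkene with ring CH2 C3 beside it in the seven-membered ring is the homoallylic pattern left when an isopropenyl group on C11 attacks an aldehyde at C4.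
- Forward order: the five-membered ring is bought as a β-keto ester; the seven-membered ring closes in step 12; the lactone ring closes last, in step 21.
- Stereochemistry: C10 from Pd/(S)-t-BuPHOX decarboxylative allylation; C7 from silane addition anti to the C10 arm and C11 from kinetic protonation (cis fusion); C12 from an (R)-4-benzyloxazolidinone alkylation; C13 from the chiral dirhodium catalyst; the C4 carbinol is removed.

Key step: step 12

Assumption: the (S)-configured t-BuPHOX ligand is taken to give the (S)-ketone in the cyclopentanone series as it does for cyclohexanones; if the sense is opposite, the (R)-ligand is used.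

**Route**

Step 1
Reactants: 1 methyl 2-oxocyclopentane-1-carboxylate; 2 allyl alcohol
Product: 3 allyl 2-oxocyclopentane-1-carboxylate
Conditions: DMAP (cat.), toluene, reflux, MeOH distilled off
Reagents that add atoms: none
Why: DMAP-catalysed transesterification of a β-keto ester runs through the acylketene, so the allyl ester should form under neutral conditions as methanol is removed.

Step 2
Reactants: 3 allyl 2-oxocyclopentane-1-carboxylate
Product: 4 allyl 1-methyl-2-oxocyclopentane-1-carboxylate (racemic)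
Conditions: MeI, K2CO3, acetone, reflux
Reagents that add atoms: iodomethane, CI
Why: C-alkylation of the stabilised β-keto ester enolate places the methyl group on the future C10; the racemate suffices because step 3 is stereoconvergent.

Step 3
Reactants: 4 allyl 1-methyl-2-oxocyclopentane-1-carboxylate
Product: 5 (S)-2-allyl-2-methylcyclopentan-1-one
Conditions: Pd2(dba)3 (2.5 mol%), (S)-t-BuPHOX (6 mol%), THF, 25 °C
Reagents that add atoms: none
Why: In this decarboxylative asymmetric Tsuji allylation, loss of CO2 gives a palladium enolate and π-allyl pair that recombine inside the chiral phosphinooxazoline pocket, so both enantiomers of 4 should converge on the (S) quaternary centre C10.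

Step 4
Reactants: 5 (S)-2-allyl-2-methylcyclopentan-1-one
Product: 6 2-[(1S)-1-methyl-2-oxocyclopentyl]acetic acid
Conditions: RuCl3 hydrate (2 mol%), NaIO4 (4.1 equiv), EtOAc/MeCN/H2O, rt
Reagents that add atoms: sodium periodate, [Na+].[O-]I(=O)(=O)=O; water, O
Why: RuO4 generated catalytically cleaves the terminal alkene oxidatively to the acid one carbon shorter (the C10 arm) and leaves the ketone and the quaternary centre untouched.

Step 5
Reactants: 6 2-[(1S)-1-methyl-2-oxocyclopentyl]acetic acid
Product: 7 methyl 2-[(1S)-1-methyl-2-oxocyclopentyl]acetate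
Conditions: MeI, K2CO3, DMF, rt
Reagents that add atoms: iodomethane, CI
Why: O-alkylation of the carboxylate gives the methyl ester, which is carried as the arm through the organometallic steps.

Step 6
Reactants: 7 methyl 2-[(1S)-1-methyl-2-oxocyclopentyl]acetate
Product: 9 methyl 2-[(1S)-1-methyl-2-(trifluoromethylsulfonyloxy)cyclopent-2-en-1-yl]acetate, via lithium enolate 8 (not isolated)
Conditions: LiHMDS (1.05 equiv), THF, −78 °C; then PhNTf2, −78 °C to rt
Reagents that add atoms: N-phenylbis(trifluoromethanesulfonimide), O=S(=O)(N(c1ccccc1)S(=O)(=O)C(F)(F)F)C(F)(F)F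
Why: The ketone can enolise only toward C7 (C10 is quaternary) and is more acidic than the hindered ester CH2, so O-triflation of the enolate should give a single enol triflate.

Step 7
Reactants: 9 methyl 2-[(1S)-1-methyl-2-(trifluoromethylsulfonyloxy)cyclopent-2-en-1-yl]acetate; 10 tributyl(1-ethoxyvinyl)stannane
Product: 12 methyl 2-[(1S)-2-acetyl-1-methylcyclopent-2-en-1-yl]acetate, via ethoxyvinyl diene 11 (not isolated)
Conditions: Pd(PPh3)4 (5 mol%), LiCl (3 equiv), THF, 65 °C; then 1 M HCl, rt
Reagents that add atoms: water, O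
Why: Stille coupling of the enol triflate (chloride-assisted) followed by acid hydrolysis of the enol ether unmasks the acetyl group (C2) conjugated with C7=C11.

Step 8
Reactants: 12 methyl 2-[(1S)-2-acetyl-1-methylcyclopent-2-en-1-yl]acetate; 13 trimethyl(3-methylbut-2-en-1-yl)silane
Product: 15 methyl 2-[(1S,2R,3R)-2-acetyl-1-methyl-3-(2-methylbut-3-en-2-yl)cyclopentyl]acetate, via titanium enolate 14 (not isolated)
Conditions: TiCl4 (2 equiv), CH2Cl2, −78 °C; then pre-cooled MeOH, −78 °C; aq. NaHCO3
Reagents that add atoms: none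
Why: In this Hosomi–Sakurai conjugate addition the γ-carbon of the silane attacks C7 of the TiCl4-activated enone and creates the quaternary C6; with TiCl4 expected to bridge the acetyl and ester carbonyls on the face of the arm, attack should come from the face of the C10 methyl group, and cold protonation of the titanium enolate from the face away from the new tert-alkyl group should set C11 cis under kinetic control.

Step 9
Reactants: 15 methyl 2-[(1S,2R,3R)-2-acetyl-1-methyl-3-(2-methylbut-3-en-2-yl)cyclopentyl]acetate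
Product: 16 methyl 2-[(1S,2S,3R)-1-methyl-3-(2-methylbut-3-en-2-yl)-2-(prop-1-en-2-yl)cyclopentyl]acetate
Conditions: Zn, CH2Br2, TiCl4, THF/CH2Cl2, 0 °C to rt
Reagents that add atoms: dibromomethane, BrCBr
Why: Takai–Lombardo methylenation uses a non-basic gem-dimetallic reagent, so the hindered methyl ketone should become the isopropenyl group without epimerising C11 or touching the ester.

Step 10
Reactants: 16 methyl 2-[(1S,2S,3R)-1-methyl-3-(2-methylbut-3-en-2-yl)-2-(prop-1-en-2-yl)cyclopentyl]acetate
Product: 18 methyl 2-[(1S,2S,3R)-3-(4-hydroxy-2-methylbutan-2-yl)-1-methyl-2-(prop-1-en-2-yl)cyclopentyl]acetate, via alkylborane 17 (not isolated)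
Conditions: 9-BBN (1.2 equiv), THF, 0 °C to rt; then 3 M NaOH, 30% H2O2, 0 °C
Reagents that add atoms: hydrogen peroxide, OO
Why: Brown hydroboration with the bulky borane should take the open terminal vinyl group in preference to the isopropenyl group, which is shielded by C10 and by the C7 substituent, and oxidation then gives the primary alcohol at C4.

Step 11
Reactants: 18 methyl 2-[(1S,2S,3R)-3-(4-hydroxy-2-methylbutan-2-yl)-1-methyl-2-(prop-1-en-2-yl)cyclopentyl]acetate
Product: 19 methyl 2-[(1S,2S,3R)-1-methyl-3-(2-methyl-4-oxobutan-2-yl)-2-(prop-1-en-2-yl)cyclopentyl]acetate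
Conditions: Dess–Martin periodinane, pyridine, CH2Cl2, 0 °C to rt
Reagents that add atoms: none
Why: Buffered Dess–Martin oxidation gives the aldehyde without acid that could trigger a premature cationic cyclisation onto the isopropenyl group.

Step 12
Reactants: 19 methyl 2-[(1S,2S,3R)-1-methyl-3-(2-methyl-4-oxobutan-2-yl)-2-(prop-1-en-2-yl)cyclopentyl]acetate
Product: 20 methyl 2-[(1S,3aR,8aS)-6-hydroxy-1,4,4-trimethyl-8-methylidenedecahydroazulen-1-yl]acetate (both C4 carbinol epimers)
Conditions: Me2AlCl (2.2 equiv), CH2Cl2, −78 to 0 °C; then aq. Rochelle salt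
Reagents that add atoms: none
Why: Me2AlCl binds the aldehyde oxygen, C4 is attacked by the terminal CH2 (C3) of the isopropenyl group while a hydrogen of its methyl group passes to oxygen through a six-centre transition state, so the C3–C4 bond forms and the double bond moves to C2=C1. The closest known reaction type is the Lewis-acid-promoted type 2 intramolecular carbonyl-ene reaction that gives 3-methylenecycloalkanols. The seven-membered ring closes with the tether on the central ene carbon (endo at the alkene, exo at the carbonyl), helped by the C6 gem-dimethyl group and the cis-1,2-disubstituted cyclopentane. The only new stereocentre, the C4 carbinol, is uncontrolled and is removed in steps 13 and 14, while the cis ring fusion is inherited from the cis C7/C11 substituents. The step needs the aldehyde to react in preference to the ester and ene closure to beat Prins-type pathways: the ester is no enophile, excess Me2AlCl saturates both carbonyls, and the methyl–aluminium bond takes up the proton of the new alcohol as methane, so no strong acid is formed.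

Step 13
Reactants: 20 methyl 2-[(1S,3aR,8aS)-6-hydroxy-1,4,4-trimethyl-8-methylidenedecahydroazulen-1-yl]acetate
Product: 21 methyl 2-[(1S,3aR,8aS)-6-(imidazole-1-carbothioyloxy)-1,4,4-trimethyl-8-methylidenedecahydroazulen-1-yl]acetate
Conditions: 1,1'-thiocarbonyldiimidazole, DMAP (cat.), ClCH2CH2Cl, 70 °C
Reagents that add atoms: 1,1'-thiocarbonyldiimidazole, S=C(n1ccnc1)n1ccnc1
Why: Neutral thioacylation of the secondary C4 alcohol gives the radical precursor without base that could touch the ester or acid that could move the exocyclic alkene.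

Step 14
Reactants: 21 methyl 2-[(1S,3aR,8aS)-6-(imidazole-1-carbothioyloxy)-1,4,4-trimethyl-8-methylidenedecahydroazulen-1-yl]acetate
Product: 22 methyl 2-[(1S,3aR,8aS)-1,4,4-trimethyl-8-methylidenedecahydroazulen-1-yl]acetate
Conditions: Bu3SnH, AIBN (cat.), toluene, 100 °C
Reagents that add atoms: none
Why: In this Barton–McCombie deoxygenation the stannyl radical adds to sulfur, β-scission gives the secondary C4 radical, and hydrogen transfer from the stannane should be faster than the reversible closure onto the homoallylic alkene.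

Step 15
Reactants: 22 methyl 2-[(1S,3aR,8aS)-1,4,4-trimethyl-8-methylidenedecahydroazulen-1-yl]acetate
Product: 23 2-[(1S,3aR,8aS)-1,4,4-trimethyl-8-methylidenedecahydroazulen-1-yl]acetic acid
Conditions: LiOH·H2O, THF/MeOH/H2O, 50 °C; then 1 M HCl
Reagents that add atoms: lithium hydroxide, [Li+].[OH-]
Why: Saponification of the hindered but unbranched ester frees the acid for attachment of the auxiliary; the alkene is inert to base.

Step 16
Reactants: 23 2-[(1S,3aR,8aS)-1,4,4-trimethyl-8-methylidenedecahydroazulen-1-yl]acetic acid; 24 (R)-4-benzyl-1,3-oxazolidin-2-one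
Product: 26 (4R)-4-benzyl-3-{2-[(1S,3aR,8aS)-1,4,4-trimethyl-8-methylidenedecahydroazulen-1-yl]acetyl}-1,3-oxazolidin-2-one, via mixed pivalic anhydride 25 (not isolated)
Conditions: PivCl, Et3N, THF, −20 °C; then 24, LiCl, −20 °C to rt
Reagents that add atoms: none
Why: N-acylation of the oxazolidinone through the mixed anhydride gives the imide needed for auxiliary control at C12, and material from the minor enantiomer of step 3 becomes a separable diastereomer here.

Step 17
Reactants: 26 (4R)-4-benzyl-3-{2-[(1S,3aR,8aS)-1,4,4-trimethyl-8-methylidenedecahydroazulen-1-yl]acetyl}-1,3-oxazolidin-2-one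
Product: 28 tert-butyl (3R)-4-[(4R)-4-benzyl-2-oxo-1,3-oxazolidin-3-yl]-4-oxo-3-[(1R,3aR,8aS)-1,4,4-trimethyl-8-methylidenedecahydroazulen-1-yl]butanoate, via sodium enolate 27 (not isolated)
Conditions: NaHMDS, THF, −78 °C; then tert-butyl bromoacetate, −78 to −30 °C
Reagents that add atoms: tert-butyl bromoacetate, BrCC(=O)OC(C)(C)C
Why: In this Evans alkylation the chelated (Z)-sodium enolate is attacked by the reactive α-bromo ester on the face opposite the benzyl group, which with the (R)-auxiliary sets C12 as R.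

Step 18
Reactants: 28 tert-butyl (3R)-4-[(4R)-4-benzyl-2-oxo-1,3-oxazolidin-3-yl]-4-oxo-3-[(1R,3aR,8aS)-1,4,4-trimethyl-8-methylidenedecahydroazulen-1-yl]butanoate
Product: 29 (2R)-2-[(1R,3aR,8aS)-1,4,4-trimethyl-8-methylidenedecahydroazulen-1-yl]butane-1,4-diol
Conditions: LiAlH4, THF, 0 °C to rt
Reagents that add atoms: none
Why: Hydride reduction cleaves the imide to the C12 hydroxymethyl group and reduces the tert-butyl ester to the hydroxyethyl arm (C13 and its CH2O), without touching the alkene or C12.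

Step 19
Reactants: 29 (2R)-2-[(1R,3aR,8aS)-1,4,4-trimethyl-8-methylidenedecahydroazulen-1-yl]butane-1,4-diol
Product: 31 (3R)-4-hydroxy-3-[(1R,3aR,8aS)-1,4,4-trimethyl-8-methylidenedecahydroazulen-1-yl]butyl 2-diazoacetate, via tosylhydrazone ester 30 (not isolated)
Conditions: TsNHN=CHCOCl (1.05 equiv), PhNMe2, CH2Cl2, −20 to 0 °C; then Et3N, 0 °C
Reagents that add atoms: glyoxylic acid chloride p-toluenesulfonylhydrazone, Cc1ccc(cc1)S(=O)(=O)NN=CC(Cl)=O
Why: The acid chloride should acylate the open primary hydroxyl of the hydroxyethyl arm in preference to the C12 carbinol, which sits next to quaternary C10, and triethylamine then expels toluenesulfinate in a Bamford–Stevens-type elimination to give the diazoacetate.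

Step 20
Reactants: 31 (3R)-4-hydroxy-3-[(1R,3aR,8aS)-1,4,4-trimethyl-8-methylidenedecahydroazulen-1-yl]butyl 2-diazoacetate
Product: 32 (3R)-4-acetoxy-3-[(1R,3aR,8aS)-1,4,4-trimethyl-8-methylidenedecahydroazulen-1-yl]butyl 2-diazoacetate
Conditions: Ac2O, pyridine, DMAP (cat.), CH2Cl2, 0 °C
Reagents that add atoms: acetic anhydride, CC(=O)OC(C)=O
Why: Buffered acetylation of the remaining hindered primary alcohol installs the acetate of the target under conditions the diazo ester tolerates.

Step 21
Reactants: 32 (3R)-4-acetoxy-3-[(1R,3aR,8aS)-1,4,4-trimethyl-8-methylidenedecahydroazulen-1-yl]butyl 2-diazoacetate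
Product: 33 (2R)-2-[(3R)-5-oxooxolan-3-yl]-2-[(1R,3aR,8aS)-1,4,4-trimethyl-8-methylidenedecahydroazulen-1-yl]ethyl acetate (target)
Conditions: Rh2(4S-MPPIM)4 (1 mol%), CH2Cl2, reflux, slow addition of 32
Reagents that add atoms: none
Why: Dirhodium-carboxamidate-catalysed intramolecular carbene insertion into a C13–H bond closes the γ-lactone (five-membered transition state favoured over other ring sizes and over attack on the remote hindered alkene), and the chiral catalyst chooses between the two diastereotopic C13 hydrogens; the 4S antipode is selected for 13R by analogy with simple 3-substituted propyl diazoacetates, the sense to be confirmed on this substrate.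

**Compound list**

1 | methyl 2-oxocyclopentane-1-carboxylate | COC(=O)C1CCCC1=O | starting material
2 | allyl alcohol | C=CCO | starting material
3 | allyl 2-oxocyclopentane-1-carboxylate | C=CCOC(=O)C1CCCC1=O | intermediate
4 | allyl 1-methyl-2-oxocyclopentane-1-carboxylate (racemic) | C=CCOC(=O)C1(C)CCCC1=O | intermediate
5 | (S)-2-allyl-2-methylcyclopentan-1-one | O=C1CCC[C@@]1(C)CC=C | intermediate
6 | 2-[(1S)-1-methyl-2-oxocyclopentyl]acetic acid | O=C1CCC[C@@]1(C)CC(=O)O | intermediate
7 | methyl 2-[(1S)-1-methyl-2-oxocyclopentyl]acetate | O=C1CCC[C@@]1(C)CC(=O)OC | intermediate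
8 | lithium enolate of 7 (C11=C7, not isolated) | [Li]OC1=CCC[C@@]1(C)CC(=O)OC | intermediate
9 | methyl 2-[(1S)-1-methyl-2-(trifluoromethylsulfonyloxy)cyclopent-2-en-1-yl]acetate | O=S(=O)(OC1=CCC[C@@]1(C)CC(=O)OC)C(F)(F)F | intermediate
10 | tributyl(1-ethoxyvinyl)stannane | CCCC[Sn](CCCC)(CCCC)C(=C)OCC | starting material
11 | methyl 2-[(1S)-2-(1-ethoxyvinyl)-1-methylcyclopent-2-en-1-yl]acetate (not isolated) | C=C(OCC)C1=CCC[C@@]1(C)CC(=O)OC | intermediate
12 | methyl 2-[(1S)-2-acetyl-1-methylcyclopent-2-en-1-yl]acetate | CC(=O)C1=CCC[C@@]1(C)CC(=O)OC | intermediate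
13 | trimethyl(3-methylbut-2-en-1-yl)silane | CC(C)=CC[Si](C)(C)C | starting material
14 | trichlorotitanium enolate of 15 (C11=C2, 7S,10S, not isolated) | CC(O[Ti](Cl)(Cl)Cl)=C1[C@H](C(C)(C)C=C)CC[C@@]1(C)CC(=O)OC | intermediate
15 | methyl 2-[(1S,2R,3R)-2-acetyl-1-methyl-3-(2-methylbut-3-en-2-yl)cyclopentyl]acetate (methyl, acetyl and tert-alkyl groups all cis) | CC(=O)[C@@H]1[C@H](C(C)(C)C=C)CC[C@@]1(C)CC(=O)OC | intermediate
16 | methyl 2-[(1S,2S,3R)-1-methyl-3-(2-methylbut-3-en-2-yl)-2-(prop-1-en-2-yl)cyclopentyl]acetate | CC(=C)[C@@H]1[C@H](C(C)(C)C=C)CC[C@@]1(C)CC(=O)OC | intermediate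
17 | B-alkyl-9-borabicyclo[3.3.1]nonane from 16, boron on the terminal vinyl carbon (not isolated) | CC(=C)[C@@H]1[C@H](C(C)(C)CCB2C3CCCC2CCC3)CC[C@@]1(C)CC(=O)OC | intermediate
18 | methyl 2-[(1S,2S,3R)-3-(4-hydroxy-2-methylbutan-2-yl)-1-methyl-2-(prop-1-en-2-yl)cyclopentyl]acetate | CC(=C)[C@@H]1[C@H](C(C)(C)CCO)CC[C@@]1(C)CC(=O)OC | intermediate
19 | methyl 2-[(1S,2S,3R)-1-methyl-3-(2-methyl-4-oxobutan-2-yl)-2-(prop-1-en-2-yl)cyclopentyl]acetate (ene precursor) | CC(=C)[C@@H]1[C@H](C(C)(C)CC=O)CC[C@@]1(C)CC(=O)OC | intermediate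
20 | methyl 2-[(1S,3aR,8aS)-6-hydroxy-1,4,4-trimethyl-8-methylidenedecahydroazulen-1-yl]acetate (cis-fused, both C4 carbinol epimers; ene product) | C=C1CC(O)CC(C)(C)[C@@H]2CC[C@@](C)(CC(=O)OC)[C@H]12 | intermediate
21 | methyl 2-[(1S,3aR,8aS)-6-(imidazole-1-carbothioyloxy)-1,4,4-trimethyl-8-methylidenedecahydroazulen-1-yl]acetate | C=C1CC(OC(=S)n2ccnc2)CC(C)(C)[C@@H]2CC[C@@](C)(CC(=O)OC)[C@H]12 | intermediate
22 | methyl 2-[(1S,3aR,8aS)-1,4,4-trimethyl-8-methylidenedecahydroazulen-1-yl]acetate | C=C1CCCC(C)(C)[C@@H]2CC[C@@](C)(CC(=O)OC)[C@H]12 | intermediate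
23 | 2-[(1S,3aR,8aS)-1,4,4-trimethyl-8-methylidenedecahydroazulen-1-yl]acetic acid | C=C1CCCC(C)(C)[C@@H]2CC[C@@](C)(CC(=O)O)[C@H]12 | intermediate
24 | (R)-4-benzyl-1,3-oxazolidin-2-one | O=C1OC[C@@H](Cc2ccccc2)N1 | starting material
25 | mixed anhydride of 23 with pivalic acid (not isolated) | C=C1CCCC(C)(C)[C@@H]2CC[C@@](C)(CC(=O)OC(=O)C(C)(C)C)[C@H]12 | intermediate
26 | (4R)-4-benzyl-3-{2-[(1S,3aR,8aS)-1,4,4-trimethyl-8-methylidenedecahydroazulen-1-yl]acetyl}-1,3-oxazolidin-2-one | C=C1CCCC(C)(C)[C@@H]2CC[C@@](C)(CC(=O)N3[C@H](Cc4ccccc4)COC3=O)[C@H]12 | intermediate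
27 | (Z)-sodium enolate of 26 (not isolated) | C=C1CCCC(C)(C)[C@@H]2CC[C@@](C)(/C=C(\O[Na])N3[C@H](Cc4ccccc4)COC3=O)[C@H]12 | intermediate
28 | tert-butyl (3R)-4-[(4R)-4-benzyl-2-oxo-1,3-oxazolidin-3-yl]-4-oxo-3-[(1R,3aR,8aS)-1,4,4-trimethyl-8-methylidenedecahydroazulen-1-yl]butanoate | C=C1CCCC(C)(C)[C@@H]2CC[C@@](C)([C@H](C(=O)N3[C@H](Cc4ccccc4)COC3=O)CC(=O)OC(C)(C)C)[C@H]12 | intermediate
29 | (2R)-2-[(1R,3aR,8aS)-1,4,4-trimethyl-8-methylidenedecahydroazulen-1-yl]butane-1,4-diol | C=C1CCCC(C)(C)[C@@H]2CC[C@@](C)([C@H](CO)CCO)[C@H]12 | intermediate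
30 | (3R)-4-hydroxy-3-[(1R,3aR,8aS)-1,4,4-trimethyl-8-methylidenedecahydroazulen-1-yl]butyl 2-(tosylhydrazinylidene)acetate (not isolated) | C=C1CCCC(C)(C)[C@@H]2CC[C@@](C)([C@H](CO)CCOC(=O)C=NNS(=O)(=O)c3ccc(C)cc3)[C@H]12 | intermediate
31 | (3R)-4-hydroxy-3-[(1R,3aR,8aS)-1,4,4-trimethyl-8-methylidenedecahydroazulen-1-yl]butyl 2-diazoacetate | C=C1CCCC(C)(C)[C@@H]2CC[C@@](C)([C@H](CO)CCOC(=O)C=[N+]=[N-])[C@H]12 | intermediate
32 | (3R)-4-acetoxy-3-[(1R,3aR,8aS)-1,4,4-trimethyl-8-methylidenedecahydroazulen-1-yl]butyl 2-diazoacetate | C=C1CCCC(C)(C)[C@@H]2CC[C@@](C)([C@H](COC(C)=O)CCOC(=O)C=[N+]=[N-])[C@H]12 | intermediate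
33 | (2R)-2-[(3R)-5-oxooxolan-3-yl]-2-[(1R,3aR,8aS)-1,4,4-trimethyl-8-methylidenedecahydroazulen-1-yl]ethyl acetate (7R,10R,11S,12R,13R in the numbering of the plan) | C=C1CCCC(C)(C)[C@@H]2CC[C@@](C)([C@H](COC(C)=O)[C@@H]3COC(=O)C3)[C@H]12 | target

**Totals**

Total step count: 21. Longest linear sequence: 21 steps, from 1 to 33.

**Steps most likely to fail**

1. Step 8. The silane may attack C7 with little preference between the methyl face and the arm face, because the two C10 substituents differ only beyond their first carbon. The titanium enolate may also equilibrate before protonation and erode the cis C7/C11 relationship.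
Fallback, setting out from 1 and 13 and returning at 15: the order of stereocentre construction is reversed, so that C7 is set by a catalyst and C10 by the large C7 substituent. Compound 1 is dehydrogenated (PhSeCl, pyridine; then H2O2) to methyl 5-oxocyclopent-1-ene-1-carboxylate F1. A Cu(OTf)2/tert-butyl-bisoxazoline-catalysed enantioselective Hosomi–Sakurai addition of 13 (ligand antipode chosen for 7R) gives methyl (2R)-2-(2-methylbut-3-en-2-yl)-5-oxocyclopentane-1-carboxylate F2. O-Triflation of the β-keto ester (NaH, Tf2O) gives methyl (5S)-5-(2-methylbut-3-en-2-yl)-2-(trifluoromethylsulfonyloxy)cyclopent-1-ene-1-carboxylate F3, and Me2CuLi replaces the triflate by methyl to give methyl (5S)-2-methyl-5-(2-methylbut-3-en-2-yl)cyclopent-1-ene-1-carboxylate F4. Saponification gives (5S)-2-methyl-5-(2-methylbut-3-en-2-yl)cyclopent-1-ene-1-carboxylic acid F5, and MeLi (2 equiv) turns it into 1-[(5S)-2-methyl-5-(2-methylbut-3-en-2-yl)cyclopent-1-en-1-yl]ethan-1-one F6. A Mukaiyama–Michael addition of tert-butyl[(1-methoxyethenyl)oxy]dimethylsilane (TiCl4, CH2Cl2, −78 °C) should then place the CH2CO2Me arm on C10 anti to the C7 tert-alkyl group, and cold protonation of the enolate gives 15.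

2. Step 21. The carbene may take the wrong diastereotopic C13 hydrogen if catalyst preference and substrate bias oppose each other, or be diverted into dimerisation or insertion elsewhere.
Fallback, setting out from 28 and returning at 33: C13 is set by a second auxiliary alkylation instead of by the catalyst. Selective LiBH4 reduction of the imide in 28 gives tert-butyl (3R)-4-hydroxy-3-[(1R,3aR,8aS)-1,4,4-trimethyl-8-methylidenedecahydroazulen-1-yl]butanoate F7, and acetylation gives the 4-acetoxy ester F8. TMSOTf/2,6-lutidine cleaves the tert-butyl ester to the acid F9, which is coupled with 24 (PivCl, Et3N, LiCl) to the imide F10. Alkylation of its sodium enolate with tert-butyl bromoacetate gives tert-butyl (3R,4R)-5-acetoxy-3-[(4R)-4-benzyl-2-oxo-1,3-oxazolidine-3-carbonyl]-4-[(1R,3aR,8aS)-1,4,4-trimethyl-8-methylidenedecahydroazulen-1-yl]pentanoate F11. LiBH4 reduction of the imide gives the 3-(hydroxymethyl) ester F12, and mild acid (PPTS, toluene, 60 °C) closes the γ-lactone to 33.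

3. Step 12. Methyl transfer from aluminium to the aldehyde, slow seven-ring closure while the ester holds the Lewis acid, or proton-driven Prins-type collapse may compete with the ene pathway.
Fallback, setting out from 19 and returning at 20: the same C3–C4 bond is formed by an intramolecular Nozaki–Hiyama allylation. Allylic chlorination of the isopropenyl group with double-bond shift (NCS, PhSeCl cat., CH2Cl2) gives methyl 2-[(1S,2R,3R)-2-(3-chloroprop-1-en-2-yl)-1-methyl-3-(2-methyl-4-oxobutan-2-yl)cyclopentyl]acetate F13. CrCl2 (LiI cat., THF) then generates the 2-substituted allylchromium species, which adds to the aldehyde and gives the same methylenecycloheptanol 20.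

**Further compounds**

F1 | step 8 | methyl 5-oxocyclopent-1-ene-1-carboxylate | COC(=O)C1=CCCC1=O
F2 | step 8 | methyl (2R)-2-(2-methylbut-3-en-2-yl)-5-oxocyclopentane-1-carboxylate (C1 epimers) | COC(=O)C1[C@H](C(C)(C)C=C)CCC1=O
F3 | step 8 | methyl (5S)-5-(2-methylbut-3-en-2-yl)-2-(trifluoromethylsulfonyloxy)cyclopent-1-ene-1-carboxylate | FC(F)(F)S(=O)(=O)OC1=C(C(=O)OC)[C@H](C(C)(C)C=C)CC1
F4 | step 8 | methyl (5S)-2-methyl-5-(2-methylbut-3-en-2-yl)cyclopent-1-ene-1-carboxylate | CC1=C(C(=O)OC)[C@H](C(C)(C)C=C)CC1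
F5 | step 8 | (5S)-2-methyl-5-(2-methylbut-3-en-2-yl)cyclopent-1-ene-1-carboxylic acid | CC1=C(C(=O)O)[C@H](C(C)(C)C=C)CC1
F6 | step 8 | 1-[(5S)-2-methyl-5-(2-methylbut-3-en-2-yl)cyclopent-1-en-1-yl]ethan-1-one | CC1=C(C(C)=O)[C@H](C(C)(C)C=C)CC1
F7 | step 21 | tert-butyl (3R)-4-hydroxy-3-[(1R,3aR,8aS)-1,4,4-trimethyl-8-methylidenedecahydroazulen-1-yl]butanoate | C=C1CCCC(C)(C)[C@@H]2CC[C@@](C)([C@H](CO)CC(=O)OC(C)(C)C)[C@H]12
F8 | step 21 | tert-butyl (3R)-4-acetoxy-3-[(1R,3aR,8aS)-1,4,4-trimethyl-8-methylidenedecahydroazulen-1-yl]butanoate | C=C1CCCC(C)(C)[C@@H]2CC[C@@](C)([C@H](COC(C)=O)CC(=O)OC(C)(C)C)[C@H]12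
F9 | step 21 | (3R)-4-acetoxy-3-[(1R,3aR,8aS)-1,4,4-trimethyl-8-methylidenedecahydroazulen-1-yl]butanoic acid | C=C1CCCC(C)(C)[C@@H]2CC[C@@](C)([C@H](COC(C)=O)CC(=O)O)[C@H]12
F10 | step 21 | (2R)-4-[(4R)-4-benzyl-2-oxo-1,3-oxazolidin-3-yl]-4-oxo-2-[(1R,3aR,8aS)-1,4,4-trimethyl-8-methylidenedecahydroazulen-1-yl]butyl acetate | C=C1CCCC(C)(C)[C@@H]2CC[C@@](C)([C@H](COC(C)=O)CC(=O)N3[C@H](Cc4ccccc4)COC3=O)[C@H]12
F11 | step 21 | tert-butyl (3R,4R)-5-acetoxy-3-[(4R)-4-benzyl-2-oxo-1,3-oxazolidine-3-carbonyl]-4-[(1R,3aR,8aS)-1,4,4-trimethyl-8-methylidenedecahydroazulen-1-yl]pentanoate | C=C1CCCC(C)(C)[C@@H]2CC[C@@](C)([C@H](COC(C)=O)[C@H](C(=O)N3[C@H](Cc4ccccc4)COC3=O)CC(=O)OC(C)(C)C)[C@H]12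
F12 | step 21 | tert-butyl (3R,4R)-5-acetoxy-3-(hydroxymethyl)-4-[(1R,3aR,8aS)-1,4,4-trimethyl-8-methylidenedecahydroazulen-1-yl]pentanoate | C=C1CCCC(C)(C)[C@@H]2CC[C@@](C)([C@H](COC(C)=O)[C@H](CO)CC(=O)OC(C)(C)C)[C@H]12
F13 | step 12 | methyl 2-[(1S,2R,3R)-2-(3-chloroprop-1-en-2-yl)-1-methyl-3-(2-methyl-4-oxobutan-2-yl)cyclopentyl]acetate | ClCC(=C)[C@@H]1[C@H](C(C)(C)CC=O)CC[C@@]1(C)CC(=O)OC
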